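The seven-membered ring (daucane numbering: C1 quaternary ring-fusion carbon, C5 ring-fusion CH, C6 ester carbinol, C7=C8–C9=O enone, C10 carbinol) is cut at C6–C7 and C1–C10. Both bonds form in one (4+3) cycloaddition of 3-methylfuran (C7–C10) with a rhodium cyclopentenyl carbene (C6, C5, C1, carrying the five-membered ring), released by decarbenation of a 7-alkenylcycloheptatriene and reacting by cyclopropanation/Cope rearrangement. The step exploits the 1,4-relation of the C10 hydroxyl and C7 across the enone: this γ-hydroxy enone is a masked furan, whose oxygen bridge, absent from the target, rigidifies the ring while C4, C5 and C6 are set and is finally opened by β-elimination.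

Key step: step 5

Remark: daucane numbering is used throughout (C1 methyl-bearing ring-fusion carbon; C2, C3 methylenes; C4 isopropyl carbinol; C5 ring-fusion CH; C6 ester carbinol; C7=C8 alkene with the methyl on C8; C9 ketone; C10 secondary carbinol). β is the face that carries the C1 methyl group; absolute configuration is as in the SMILES.

Step 1
Reactants: 1 3-methylcyclopent-2-en-1-one
Product: 2 2-bromo-3-methylcyclopent-2-en-1-one
Conditions: Br2, CH2Cl2, 0 °C; then Et3N, 0 °C → rt
Reagents that add atoms: bromine, BrBr
Why: Addition of bromine across the enone and triethylamine-induced dehydrobromination (α-bromination of an enone by addition–elimination) gives the α-bromoenone; no stereocentre is formed.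

Step 2
Reactants: 2 2-bromo-3-methylcyclopent-2-en-1-one
Product: 3 (S)-2-bromo-3-methylcyclopent-2-en-1-ol
Conditions: (R)-Me-CBS oxazaborolidine [(R)-1-methyl-3,3-diphenyltetrahydro-1H,3H-pyrrolo[1,2-c][1,3,2]oxazaborole] (10 mol %), BH3·SMe2, THF, −20 °C
Reagents that add atoms: none
Why: Corey–Bakshi–Shibata reduction, in which the bromoalkenyl arm acts as the large substituent, so the (R)-catalyst should deliver hydride to the face that gives the (S)-carbinol (the future C4).

Step 3
Reactants: 3 (S)-2-bromo-3-methylcyclopent-2-en-1-ol
Product: 4 (S)-(2-bromo-3-methylcyclopent-2-en-1-yloxy)(tert-butyl)dimethylsilane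
Conditions: t-BuMe2SiCl, imidazole, DMF, rt
Reagents that add atoms: tert-butyldimethylsilyl chloride, CC(C)(C)[Si](C)(C)Cl
Why: Standard silylation of a secondary alcohol installs the bulky ether that later shields the β face; C4 is untouched.

Step 4
Reactants: 4 (S)-(2-bromo-3-methylcyclopent-2-en-1-yloxy)(tert-butyl)dimethylsilane; 5 tropylium tetrafluoroborate
Product: 7 7-[(S)-5-(tert-butyldimethylsilyloxy)-2-methylcyclopent-1-en-1-yl]cyclohepta-1,3,5-triene, via vinyllithium 6 (not isolated)
Conditions: t-BuLi (2.1 equiv), Et2O/THF, −78 °C; then 5, −78 °C → rt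
Reagents that add atoms: none
Why: Bromine–lithium exchange gives vinyllithium 6, which is captured by the tropylium cation (nucleophilic addition to a stabilised carbocation) to give the 7-alkenylcycloheptatriene; C4 is not involved and the silyl ether is not placed for migration at −78 °C.

Step 5
Reactants: 7 7-[(S)-5-(tert-butyldimethylsilyloxy)-2-methylcyclopent-1-en-1-yl]cyclohepta-1,3,5-triene; 8 3-methylfuran
Product: 10 oxygen-bridged tricyclic diene (7β,10β-epoxy bridge; C5=C6 and C8=C9; 1β-methyl; 8-methyl; 4β-silyloxy), via cis-divinylcyclopropane 9 (not isolated)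
Conditions: Rh2(O2CCF3)4 (5 mol %), 8 (5 equiv), ClCH2CH2Cl, 40 °C, then 80 °C
Reagents that add atoms: none
Why: The dirhodium carboxylate cleaves the norcaradiene tautomer of 7 with loss of benzene (retro-Buchner decarbenation) to give a rhodium cyclopentenyl carbene whose carbene carbon is C6; this electrophilic carbene adds to the C2=C3 bond of 8 (C6 to the furan α-carbon next to the methyl-bearing carbon, the more nucleophilic position as in electrophilic substitution of 3-methylfuran) to give cis-divinylcyclopropane 9, which rearranges by a Cope [3,3] shift that joins C1 to C10 and breaks the cyclopropane. The closest known reaction type is the (4+3) cycloaddition of rhodium vinyl carbenes with furans and 1,3-dienes by tandem cyclopropanation/Cope rearrangement. The three-membered ring closes by [2+1] carbene transfer and the seven-membered carbocycle by the [3,3] sigmatropic ring expansion through a boat transition state, the furan oxygen becoming the C7–O–C10 bridge of an 8-oxabicyclo[3.2.1]octadiene. In that boat the C1 methyl group, held cis to C6 by the cyclopentene ring, must point to the oxygen bridge, which fixes C1 relative to C7 and C10 (methyl and C10 oxygen cis). The absolute sense comes from C4: the furan approaches the carbene, and stacks in the Cope transition state, on the cyclopentene face anti to the bulky silyloxy group, so the C1 methyl group ends cis to the C4 oxygen. The step needs regioselectivity on the furan, cis-selective cyclopropanation and this facial bias; they are secured by the 3-methyl group, by the cis preference typical of these donor rhodium carbenes and by the C4 silyl ether.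

Step 6
Reactants: 10 oxygen-bridged tricyclic diene (4β-silyloxy)
Product: 11 allylic alcohol (as 10 with 4β-OH)
Conditions: Bu4NF, THF, 0 °C → rt
Reagents that add atoms: none
Why: Fluoride-mediated desilylation frees the C4 allylic alcohol that directs the next step; no stereocentre changes.

Step 7
Reactants: 11 allylic alcohol (4β-OH)
Product: 12 epoxy alcohol (5β,6β-epoxide of 11)
Conditions: VO(acac)2 (5 mol %), t-BuOOH, CH2Cl2, 0 °C → rt
Reagents that add atoms: tert-butyl hydroperoxide, CC(C)(C)OO
Why: Hydroxyl-directed vanadium-catalysed epoxidation (Sharpless–Michaelson) reacts only at the allylic C5=C6 alkene and delivers oxygen syn to the C4 hydroxyl, that is to the β face, which sets C5 and C6.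

Step 8
Reactants: 12 epoxy alcohol (5β,6β-epoxide; 4β-OH)
Product: 13 β-hydroxy ketone (4-oxo; 5α-H; 6β-OH; C8=C9; 7β,10β-epoxy bridge)
Conditions: BF3·OEt2, CH2Cl2, −78 °C; NaHCO3 quench
Reagents that add atoms: none
Why: Semipinacol rearrangement of a 2,3-epoxy alcohol with 1,2-hydride shift (non-aldol aldol type): the Lewis acid opens the epoxide at tertiary C5 and the C4 hydrogen, on the α face opposite the breaking C5–O bond, migrates to C5, which gives the C4 ketone, the trans ring fusion (C5–H anti to the C1 methyl group, the cyclopentane bond equatorial on the bridged chair) and keeps the 6β-oxygen.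

Step 9
Reactants: 13 β-hydroxy ketone (4-oxo; 5α-H; 6β-OH)
Product: 14 diol (4β-OH; 4α-isopropyl; 5α-H; 6β-OH; C8=C9; 7β,10β-epoxy bridge)
Conditions: i-PrMgCl, CeCl3, THF, −78 → −20 °C
Reagents that add atoms: isopropylmagnesium chloride, CC(C)[Mg]Cl
Why: Organocerium (Imamoto) 1,2-addition suppresses enolisation and reduction of the hindered β-hydroxy ketone, and the nucleophile should enter C4 from the α face, beside the axial C5 hydrogen and away from the C1 methyl group and the metal-bound C6 alkoxide, so the new hydroxyl is β.

Step 10
Reactants: 14 diol (4β-OH; 4α-isopropyl; 6β-OH; C8=C9)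
Product: 16 bridged diketone (6,9-dioxo; 4β-OH; 4α-isopropyl; 5α-H; 8α-methyl; 7β,10β-epoxy bridge), via organoborane 15 (not isolated)
Conditions: BH3·THF, THF, 0 °C → rt; then N-methylmorpholine N-oxide, n-Pr4NRuO4 (10 mol %), 4 Å sieves, CH2Cl2, rt
Reagents that add atoms: N-methylmorpholine N-oxide, C[N+]1([O-])CCOCC1
Why: Hydroboration of the strained C8=C9 alkene from the exo face puts boron on the less substituted C9, and amine-oxide oxidation of the C–B bond followed by perruthenate (Ley–Griffith) oxidation in the same flask turns C9 and the mis-set C6 carbinol into ketones; C6 is deliberately erased, C5 keeps its more stable trans configuration and the C8 centre is removed later.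

Step 11
Reactants: 16 bridged diketone (6,9-dioxo; 4β-OH)
Product: 17 6α-alcohol (6α-OH; 9-oxo; 4β-OH; 7β,10β-epoxy bridge)
Conditions: Me4NBH(OAc)3, MeCN/AcOH, −20 → 0 °C
Reagents that add atoms: none
Why: Evans–Saksena hydroxyl-directed reduction: the β-hydroxyl on C4 exchanges onto boron and delivers hydride through a six-membered transition state to the β face of the C6 ketone, which gives the 6α-alcohol, while the C9 ketone has no free hydroxyl neighbour and is not reduced.

Step 12
Reactants: 17 6α-alcohol (9-oxo; 4β-OH); 18 4-methoxybenzoyl chloride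
Product: 20 target 4β,10β-dihydroxy-6α-(4-methoxybenzoyloxy)dauc-7-en-9-one, via bridged anisoate 19 (not isolated)
Conditions: 18, 4-(dimethylamino)pyridine, pyridine, CH2Cl2, 0 °C → rt; MeOH; then 1,8-diazabicyclo[5.4.0]undec-7-ene, 0 °C
Reagents that add atoms: none
Why: Nucleophile-catalysed acylation esterifies the only secondary hydroxyl (the tertiary C4–OH is inert), and the amidine base then removes the C8 hydrogen α to the C9 ketone so that the enolate expels the C7 oxygen (E1cB β-elimination), which opens the bridge to the C7=C8 enone and frees the C10 hydroxyl with its configuration unchanged.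

Compound list
1 | 3-methylcyclopent-2-en-1-one | CC1=CC(=O)CC1 | starting material
2 | 2-bromo-3-methylcyclopent-2-en-1-one | CC1=C(Br)C(=O)CC1 | intermediate
3 | (S)-2-bromo-3-methylcyclopent-2-en-1-ol | O[C@H]1CCC(C)=C1Br | intermediate
4 | (S)-(2-bromo-3-methylcyclopent-2-en-1-yloxy)(tert-butyl)dimethylsilane | CC(C)(C)[Si](C)(C)O[C@H]1CCC(C)=C1Br | intermediate
5 | tropylium tetrafluoroborate | [CH+]1C=CC=CC=C1.F[B-](F)(F)F | starting material
6 | (S)-[5-(tert-butyldimethylsilyloxy)-2-methylcyclopent-1-en-1-yl]lithium (not isolated) | CC(C)(C)[Si](C)(C)O[C@H]1CCC(C)=C1[Li] | intermediate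
7 | 7-[(S)-5-(tert-butyldimethylsilyloxy)-2-methylcyclopent-1-en-1-yl]cyclohepta-1,3,5-triene | CC(C)(C)[Si](C)(C)O[C@H]1CCC(C)=C1C2C=CC=CC=C2 | intermediate
8 | 3-methylfuran | Cc1ccoc1 | starting material
9 | cis-divinylcyclopropane: 6-endo-[(S)-5-(tert-butyldimethylsilyloxy)-2-methylcyclopent-1-en-1-yl]-5-methyl-2-oxabicyclo[3.1.0]hex-3-ene (not isolated) | C[C@]12C=CO[C@H]1[C@H]2C1=C(C)CC[C@@H]1O[Si](C)(C)C(C)(C)C | intermediate
10 | oxygen-bridged tricyclic diene: hydroazulene with C5=C6 and C8=C9 double bonds, 1β-methyl, 8-methyl, 4β-(tert-butyldimethylsilyloxy), 7β,10β-epoxy bridge | CC(C)(C)[Si](C)(C)O[C@H]1CC[C@]2(C)[C@H]3O[C@H](C(C)=C3)C=C12 | intermediate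
11 | allylic alcohol: as 10 with 4β-OH | O[C@H]1CC[C@]2(C)[C@H]3O[C@H](C(C)=C3)C=C12 | intermediate
12 | epoxy alcohol: 5β,6β-epoxide of 11 | O[C@H]1CC[C@]2(C)[C@H]3O[C@H](C(C)=C3)[C@H]4O[C@@]124 | intermediate
13 | β-hydroxy ketone: 4-oxo, 5α-H, 6β-OH, C8=C9, 7β,10β-epoxy bridge, 1β-methyl | O=C1CC[C@]2(C)[C@H]3O[C@H](C(C)=C3)[C@@H](O)[C@@H]12 | intermediate
14 | diol: 4β-OH, 4α-isopropyl, 5α-H, 6β-OH, C8=C9, 7β,10β-epoxy bridge | O[C@@]1(C(C)C)CC[C@]2(C)[C@H]3O[C@H](C(C)=C3)[C@@H](O)[C@@H]12 | intermediate
15 | organoborane: 9β-BH2 (8β-H, 8α-methyl) with the C4 and C6 oxygens as O–BH2, drawn monomeric (not isolated) | [BH2]O[C@@]1(C(C)C)CC[C@]2(C)[C@H]3O[C@H]([C@@H](C)[C@@H]3[BH2])[C@@H](O[BH2])[C@@H]12 | intermediate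
16 | bridged diketone: 6,9-dioxo, 4β-OH, 4α-isopropyl, 5α-H, 8α-methyl, 7β,10β-epoxy bridge | O[C@@]1(C(C)C)CC[C@]2(C)[C@H]3O[C@H]([C@@H](C)C3=O)C(=O)[C@@H]12 | intermediate
17 | 6α-alcohol of 16 (9-ketone kept) | O[C@@]1(C(C)C)CC[C@]2(C)[C@H]3O[C@H]([C@@H](C)C3=O)[C@H](O)[C@@H]12 | intermediate
18 | 4-methoxybenzoyl chloride | COc1ccc(cc1)C(Cl)=O | starting material
19 | bridged anisoate: 6α-(4-methoxybenzoate) of 17 (not isolated) | O[C@@]1(C(C)C)CC[C@]2(C)[C@H]3O[C@H]([C@@H](C)C3=O)[C@H](OC(=O)c4ccc(OC)cc4)[C@@H]12 | intermediate
20 | 4β,10β-dihydroxy-6α-(4-methoxybenzoyloxy)dauc-7-en-9-one (1β-methyl, 5α-H) | COc1ccc(C(=O)O[C@H]2C=C(C)C(=O)[C@H](O)[C@@]3(C)CC[C@@](O)(C(C)C)[C@H]23)cc1 | target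

Total step count: 12
Longest linear sequence: 12 steps (1 → 20)

Steps most likely to fail

Step 5. The decarbenation of the hindered cycloheptatriene may be too slow, or the rhodium carbene may be lost to cyclopropene formation or C–H insertion before it meets the furan; carbene attack at the unsubstituted furan α-carbon would also erode regioselectivity. The fallback sets out from 4 and replaces the rhodium carbene by a zinc carbenoid. Bromine–lithium exchange (t-BuLi) and formylation with DMF should give (S)-5-(tert-butyldimethylsilyloxy)-2-methylcyclopent-1-ene-1-carbaldehyde F1. Deoxygenative cyclopropanation of 8 with the zinc carbenoid of this enal (Zn(Hg), Me3SiCl, Et2O; Simmons–Smith-type carbenoid from a carbonyl compound) should give cis-divinylcyclopropane 9, now isolated. Heating 9 in toluene (Cope rearrangement) brings the route back at 10.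

Step 8. The epoxide may open with hydride shift from C6 instead of C4 (Meinwald pathway), or the aldol product may dehydrate under the Lewis acid.

Step 10. The amine oxide and the N-methylmorpholine formed from it may trigger premature β-elimination of the oxygen bridge in the nascent C9 ketone and expose the C10 carbinol to the perruthenate, or oxidation of the alkylborane may stall. The fallback sets out from 14 and separates the two events. Hydroboration with oxidative work-up (BH3·THF; then NaBO3·4H2O) should give the 6β,9β-dihydroxy triol F2. Buffered Dess–Martin periodinane (NaHCO3, CH2Cl2) then oxidises both secondary carbinols under non-basic conditions and returns to the route at 16.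

Further compounds
F1 | step 5 | (S)-5-(tert-butyldimethylsilyloxy)-2-methylcyclopent-1-ene-1-carbaldehyde | CC(C)(C)[Si](C)(C)O[C@H]1CCC(C)=C1C=O
F2 | step 10 | triol: 4β-OH, 4α-isopropyl, 6β-OH, 9β-OH, 8α-methyl, 7β,10β-epoxy bridge | O[C@@]1(C(C)C)CC[C@]2(C)[C@H]3O[C@H]([C@@H](C)[C@@H]3O)[C@@H](O)[C@@H]12
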